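Each X made in this flask costs two L, not one, because the D that J and L release together is taken up at once as L.D: K2 times the charged c(L) is 1900, so you may take the fast step as balanced, with free D a trace and L.D counted as equal to X. Meanwhile G competes with L for J.

| flask | J | L | G | time | remark |
|---|---|---|---|---|---|
| Monday's | 0.50 M (in portions, 2) | 0.525 M | 0.500 M | 15 h | the portions of J follow each other after 1.2 h, the first at the start |
| Saturday's | 0.50 M (in portions, 2) | 0.525 M | 0.500 M | 15 h | the portions of J follow each other after 2.5 h, the first at the start |
| Friday's | 0.50 M (in portions, 2) | 0.525 M | 0.500 M | 15 h | the portions of J follow each other after 5.0 h, the first at the start |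

    J + L → D + X (k1 = 4.19 × 10⁻⁵ M⁻¹ s⁻¹)
    L + D ⇌ L.D, settled at all times (K2 = 3580 M⁻¹)
    J + G → J.G (k3 = 1.01 × 10⁻⁴ M⁻¹ s⁻¹)

- "hardly changes" means that all values lie within two and a half points (for a concentration: within two and a half percent of the largest)
- run time (Monday's): 15 h

* amount of X at the end, in percent of the J charged for Monday's, Saturday's, Friday's, in this order
* the course of these numbers from the first flask to the last (falls all the way / hardly changes / falls, then rises / rises, then falls / rises all the way)

With the binding so tight, the two consumers obey

dc(L)/dt = −2 k1 c(J) c(L)

dc(G)/dt = −k3 c(J) c(G)

Divide one by the other and c(J) cancels, so the portions drop out of the path that L and G follow together: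

c(L)/c(L, charged) = [c(G)/c(G, charged)]^m, with m = 0.830

I call m the drain exponent, twice k1 over k3: a selectivity factor with L counted double, giving the fractional loss of free L per fractional loss of G.

You can reach the ceiling of X, the yield once the charged J has become X and J.G, in two ways. The quick way freezes the split of J at its value for the charges:

k1 c(L) / [k1 c(L) + k3 c(G)] = 30.3 %

The second way uses the path. X is the free L lost divided by 2, J.G is the G lost, and the charges of J and G are equal at 0.50 M, so the remaining fraction g of G satisfies

g = [c(L, charged) / (2 c(G, charged))] (1 − g^m)

One Newton step from 0.5 gives g = 0.319, with free L at 38.7 % of its charge and X at 31.9 %.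

The two part by 1.6 percentage points, and the quick way is the one that cheats: with m below one, G loses a larger fraction than L, so the ratio c(L)/c(G) climbs as the run goes on, and the frozen split misses that climb.

Time comes next. J's half-life is 2.66 h at the charges but 7.83 h near the ceiling, and the run lasts 1.92 of the longer ones. I therefore commit to X below 31.9 % at the end, and lower on Friday's than on Monday's, because the second portion has 10.0 h on Friday's against 13.8 h on Monday's.

The forecast gives 28.1 %, 27.7 % and 26.8 %, a row that hardly changes, holding that “the split between X and J.G is set by the L/G competition alone, not by the dosing schedule”.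

The simulation gives 28.1 %, 27.7 % and 26.8 %, a row that hardly changes; at 150 h Monday's flask holds X at 32.1 %, G at 32.1 % and L at 39.0 %.

In Monday's flask at 3.28 h, J goes to J.G 2.2 times as fast as to X, with half-lives of J by these two paths of 5.5 h against 12 h, and at 15.0 h G stands at 39.7 %, which the drain exponent 0.830 turns into L at 46.5 %, beside the 46.5 % in the flask. In Friday's flask G stands at 42.3 % at 15.0 h, and the same exponent gives L at 49.0 % and X at 26.8 %, against 49.0 % and 26.8 % in the flask.

The rate constants were set for the occasion; what happens was integrated by code.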